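Set the 5.0 d before Monday's change of temperature against the substrate's lifetime at 70 °C, and one of the three flasks nearly drops out of the question.

in all of them: substrate 20 mM; first nucleophile 30.0 mM; second nucleophile 36.0 mM; time 10 d
- Wednesday's: temperature 70 °C
- Thursday's: temperature 85 °C
- Monday's: at 70 °C until 5.0 d, from then on at 85 °C

1. the best flask by amount of target, in percent of the substrate charged; "all alike" if 1.5 percentage points covers them all (Wednesday's / Thursday's / Monday's / all alike)
2. amount of target at the end, in percent of the substrate charged, Wednesday's
3. amount of target at the end, in percent of the substrate charged, Thursday's
4. amount of target at the end, in percent of the substrate charged, Monday's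

- in percentages every species weighs as the substrate in it: one side product B counts as two
- constants are those at 70 °C; use the activation energies for any other temperature

    substrate → intermediate (k1 = 0.043 h⁻¹, Ea1 = 106 kJ mol⁻¹)
    first nucleophile + intermediate → target (k2 = 5.9 L mol⁻¹ h⁻¹, Ea2 = 57.0 kJ mol⁻¹)
    second nucleophile + intermediate → other capture product (k3 = 4.3 L mol⁻¹ h⁻¹, Ea3 = 56.0 kJ mol⁻¹)
    intermediate → side product A (k4 = 0.0069 h⁻¹, Ea4 = 115 kJ mol⁻¹)
    substrate + intermediate → side product B (k5 = 1.3 L mol⁻¹ h⁻¹, Ea5 = 65.0 kJ mol⁻¹)
    (constants at 70 °C)

The substrate gives an intermediate. The first nucleophile turns that into target and the second into the other capture product, while some intermediate falls to side product A or joins a substrate as side product B.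

Does Monday's heat come in time? The substrate's lifetime is 23.3 h, so the wait before the change holds 5.16 lifetimes. That first step by itself leaves 0.574% of the charge, hardly any, and we expect Monday's flask to read as Wednesday's.

Where, then, does the intermediate go? At the charged amounts the two nucleophiles take it at 0.332 h⁻¹ together, 7.72 times the substrate's constant, so it is short-lived and its fate is a race. We carry the split ratio, the rate of capture by the first nucleophile over the rate of capture by the second, 1.14, a selectivity factor. The two captures differ in activation energy by 1.00 kJ mol⁻¹, far less than either, so we hold the ratio at both temperatures. It gives target 53.3% of the capture. At starting rates the side steps cost 9.92% against capture. Side product B counts double but the substrate falls, and we let these two cancel. Our figure for Wednesday's and Monday's is 48.1%.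

Does Thursday's heat cost more than the margin? The step to side product A has a higher activation energy than capture by the first nucleophile, and scaling the capture's speed-up by activation energy makes that step gain 2.34 times on capture. That takes 1.5 percentage points off Thursday's target, about the margin of 1.5 points itself, so our reckoning stops without choosing a side.

The forecast is 47.2%, 46.4% and 47.2%, hence all alike, holding that “the yield is set by the split of a short-lived intermediate”. Its figure for Wednesday's lies below our 48.1%, and its gap between Wednesday's and Thursday's is 0.8 points, narrower than ours.

The flasks give 47.4%, 46.3% and 47.4%, which is all alike, with Thursday's 1.1 points below Wednesday's.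

In Thursday's flask, with the constants held at their 70 °C values and each nucleophile taken at the mean of its start and end fractions, the split ratio becomes 1.09, and target over other capture product reads 1.10. The neighbour of Thursday's charged with 18 mM of first nucleophile has a split ratio of 0.686, or 0.650 with its own end fractions. That neighbour ends with 33.9% target and 51.8% other capture product, a ratio of 0.654.

The constants used here were chosen freely; the flask was simulated.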